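**Remark on the chemistry:** target 22 is treated as its aromatic polyphenol tautomer. Chromanone positions are O1, C2–C4, C4a, C5–C8, C8a; ring B positions are C1'–C6', with C1' carrying the bridge.

## Analysis of the target

Target 22 is a methylene-bridged dimeric acylphloroglucinol. Its 2,2-dimethylchroman-4-one arene (ring A) carries hydroxyls at C5 and C7, a methyl at C6 and, at C8, a CH2 bridge to ring B, a 2,4,6-trihydroxy-3-methyl-5-(2-methylpropanoyl)phenyl group. There is no stereocentre and no double-bond geometry (C2 is a gem-dimethyl carbon), so the problem is one of regiochemistry only. Both arenes are hexasubstituted, and the three oxygens of ring A end up chemically different: O1 lies in the pyranone, O5 is hydrogen-bonded to the C4 carbonyl and O7 is free. The sensitive elements are the electron-rich diarylmethane (cleaved or scrambled by strong acid through ipso-protonation), the air-sensitive free polyphenols, and the pyranone, which can open by retro-oxa-Michael reaction and re-close on O5 once O5 is free. The difficulty is to join two different phloroglucinol units of similar nucleophilicity through one carbon without forming homodimers, and to decide which ring A oxygen becomes O1. The strategy rests on C8: it bears the bridge and lies between the oxygenated carbons C8a and C7. A two-carbon ynol ether that already carries the ring B benzyl group can therefore supply C8 and C7, and a four-carbon cyclobutenone supplies C8a, C6, C5 and C4a. Ring A is thus grown from the bridge with its oxygens differentiated from the outset (free OH at C8a, silyl ether at C7, ethyl ether at C5).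

## Retrosynthetic reasoning

**22 back to 21 and 20.** The O–alkyl bonds of three methyl ethers and one ethyl ether are cut last, and before them the O–Si bond at C7. Free phloroglucinols oxidise readily, and a free O5 would allow the pyranone to scramble, so all phenols stay masked until the end. The forward steps must remove a hindered aryl silyl ether and four alkyl ethers without breaking the methylene bridge.

**20 back to 18 and 19.** The C5'–C(=O) bond of ring B is cut. C5' is the only arene C–H left in 18, and a ketone could not be carried through the organolithium chemistry that builds the alkyne. Placing this acylation after ring A is fully substituted and carbonyl-deactivated removes any competition from ring A. The forward reaction is a Friedel–Crafts acylation with acid chloride 19 at a position flanked by two methoxy groups.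

**18 back to 17, 16, and then 14 plus 15.** The pyranone is opened at O1–C2 (oxa-Michael) and at C4–C4a (acyl shift from oxygen to carbon), which leads to the aryl ester 16 of phenol 14 and acid chloride 15. All five carbons C2, C3, C4 and the two methyls come from one reagent. Phenol 14 has a single hydroxyl, ortho to the single ring A C–H, so the substrate dictates both where the acyl group lands and which oxygen closes the ring. The forward acyl shift has to run under neutral conditions because of the silyl ether and the bridge, hence a photochemical rather than a Lewis-acid Fries reaction.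

**14 back to 3 and 9 (key disconnection).** Ring A is taken apart at C8–C8a, C6–C7 and C4a–C8a. This splits it into cyclobutenone 3 (its C1, C2, C3, C4 become C8a, C6, C5, C4a) and siloxyalkyne 9 (its two alkyne carbons become C8 and C7). The bridge and the whole of ring B travel with the alkyne, so the unsymmetrical diarylmethane never has to be made by coupling two phenols. The forward cascade must bond the benzyl-bearing alkyne carbon to the ketene carbonyl carbon, so that the one free hydroxyl ends up next to the bridge.

**9 back to 6, 5 and 4.** The siloxyalkyne is traced to arylacetic ester 6 by a one-carbon homologation with 1,2-shift: the inserted carbon becomes C8 and the ester carbon becomes C7. Ester 6 comes from keto ester 5 by benzylic deoxygenation, and 5 from arene 4 by acylation at one of its two equivalent free positions. These are robust polar steps, so the risk is kept for the key step.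

**3 back to 2 and 1.** The cyclobutenone is cut across two ring bonds into ynol ether 1 and a two-carbon ketene unit, which is introduced in halogenated form and then dehalogenated reductively. The polarity of 1 fixes OEt at C3 and methyl at C2 of 3.

## Alternatives that were turned down

**Alternative 1:** Both aryl–acyl bonds (C4a–C4 on ring A and C5'–CO on ring B) are cut together, back to the mixed diester A2 of the symmetric bisphenol A3, which already contains the bridge. In the forward key step, irradiation of A2 would move the 3-methylbut-2-enoyl and the 2-methylpropanoyl group each from oxygen to the only free ortho carbon of its own ring, giving A1.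
- For: it exploits the hidden symmetry of the two C-methylphloroglucinol units, the para positions are blocked by methyl so each shift has one regiochemical outcome, and the pyranone oxygen is automatically the one next to the bridge. It would need roughly half the steps of the chosen route, so on step economy it is clearly stronger.
- Against: A3 must be desymmetrised by two different O-acylations (with 15 and 19), which is statistical at the first acylation. Two photo-Fries events must also succeed in one molecule. After the first, the new ortho-hydroxyaryl ketone dissipates excitation by excited-state proton transfer and absorbs most of the light, so the second shift is expected to stall. Cage escape on either ring multiplies the by-products. Making A3 by one-carbon bridging of a phenol with two equivalent free ortho positions also invites oligomers.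
- Comparison: the chosen route is longer but forms each C–C bond with a single possible outcome, irradiates only one ester chromophore, and differentiates ring A's oxygens by construction.

**Alternative 2:** Ring A is cut at C8–C8a, C5–C6, C7–C8 and C4a–C5, back to the dihydropyranone diazo ketone A5 and siloxypropyne A6, so the pyranone is present from the start. In the forward key step, light triggers a Wolff shift in A5 (forming C8–C8a). The resulting vinylketene adds A6, and 4π opening followed by 6π closure gives chromanone A4, with O5 free, O7 silylated and C8 as C–H.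
- For: no acyl shift or oxa-Michael step is needed, there is no question which oxygen is O1, the ketene forms at room temperature, and A4 already has the right oxidation level. On all these points it is as strong as or stronger than the chosen route, which spends three operations on the pyranone.
- Against: C8 emerges unsubstituted, so the bridge to ring B still has to be made at a hindered position of a carbonyl-deactivated arene. That brings back the coupling of two phenolic units through one carbon, with its homo- and heterodimer mixtures, as the last C–C bond. A5 also needs several steps including a diazo transfer or diazoalkane acylation.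
- Comparison: the chosen strategy uses the same pericyclic cascade but lets the alkyne carry ring B, so the bridge carbon is part of the annulation.

**Alternative 3:** The pyran ring is cut at C3–C4 and O1–C2, back to salicylaldehyde A8 and isobutene A9. In the forward key step, the Lewis-acid-activated aldehyde A8, an oxygen-stabilised ortho-quinone-methide-like cation, would be attacked by A9 at the aldehyde carbon, and the phenol oxygen would trap the tertiary cation to give racemic chromanol A7.
- For: two bonds and the ring form in one step from a feedstock alkene. For building the 2,2-dimethylpyran alone this is shorter than the ester, photo-Fries and oxa-Michael sequence used here.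
- Against: A7 is at the alcohol oxidation level with a stereocentre that must be oxidised away. Its benzylic hydroxyl, flanked by donor oxygens, should ionise under the same Lewis acid and lead to elimination or arylation. The aldehyde of A8 is deactivated by three donor oxygens while A9 is prone to cationic oligomerisation. A8 needs one specific phenol of three to be free. As in alternative 2, C8 remains C–H and the bridge is unsolved.
- Comparison: the chosen route reaches the ketone directly and has the bridge in place before ring A exists.

Key step: step 6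

## Route

**Step 1**
Reactants: 1 1-ethoxyprop-1-yne
Product: 2 4,4-dichloro-3-ethoxy-2-methylcyclobut-2-en-1-one
Conditions: Cl3CCOCl, Zn–Cu couple, Et2O/DME, 0 °C → rt; crude used directly
Reagents that add atoms: trichloroacetyl chloride, ClC(=O)C(Cl)(Cl)Cl
Why: Dichloroketene, formed by zinc dechlorination of the acid chloride, should add to the electron-rich ynol ether in a polar [2+2] cycloaddition. The nucleophilic methyl-bearing alkyne carbon bonds to the ketene carbonyl carbon, which fixes methyl at C2 and OEt at C3.

**Step 2**
Reactants: 2 4,4-dichloro-3-ethoxy-2-methylcyclobut-2-en-1-one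
Product: 3 3-ethoxy-2-methylcyclobut-2-en-1-one
Conditions: Zn dust, AcOH, TMEDA, EtOH, 0 °C → rt
Reagents that add atoms: none
Why: Reductive dehalogenation of the α,α-dichloro ketone through its zinc enolate and protonation should remove both chlorines. The vinylogous ester is not reduced under these buffered conditions.

**Step 3**
Reactants: 4 1,3,5-trimethoxy-2-methylbenzene
Product: 5 ethyl 2-oxo-2-(2,4,6-trimethoxy-3-methylphenyl)acetate
Conditions: ClCOCO2Et, TiCl4, CH2Cl2, −20 → 0 °C
Reagents that add atoms: ethyl chlorooxoacetate, CCOC(=O)C(Cl)=O
Why: Friedel–Crafts acylation. Arene 4 has two equivalent free positions, each flanked by two methoxy groups, and the keto ester product is deactivated, so monoacylation at one of them is the only expected outcome.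

**Step 4**
Reactants: 5 ethyl 2-oxo-2-(2,4,6-trimethoxy-3-methylphenyl)acetate
Product: 6 ethyl 2-(2,4,6-trimethoxy-3-methylphenyl)acetate
Conditions: Et3SiH, CF3CO2H, CH2Cl2, 0 °C → rt
Reagents that add atoms: none
Why: Ionic hydrogenation. The protonated aryl ketone and then the derived benzylic alcohol give cations strongly stabilised by the trimethoxyaryl ring, each reduced by hydride from the silane; the ester is inert.

**Step 5**
Reactants: 6 ethyl 2-(2,4,6-trimethoxy-3-methylphenyl)acetate
Product: 9 triisopropyl{[3-(2,4,6-trimethoxy-3-methylphenyl)prop-1-yn-1-yl]oxy}silane, via lithium dibromoenolate 7 (not isolated), via lithium ynolate 8 (not isolated)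
Conditions: CH2Br2, lithium 2,2,6,6-tetramethylpiperidide, THF, −78 °C; LiN(SiMe3)2; n-BuLi, −78 → 25 °C; i-Pr3SiCl, −78 → 0 °C
Reagents that add atoms: dibromomethane, BrCBr; chlorotriisopropylsilane, CC(C)[Si](Cl)(C(C)C)C(C)C
Why: Kowalski ester homologation. Dibromomethyllithium adds to the ester, enolate 7 undergoes bromine–lithium exchange and 1,2-shift of the arylmethyl group to give ynolate 8, and the bulky silyl chloride silylates 8 on oxygen. The inserted carbon becomes C8 and the former ester carbon becomes the oxygen-bearing C7.

**Step 6**
Reactants: 3 3-ethoxy-2-methylcyclobut-2-en-1-one; 9 triisopropyl{[3-(2,4,6-trimethoxy-3-methylphenyl)prop-1-yn-1-yl]oxy}silane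
Product: 14 5-ethoxy-4-methyl-3-(triisopropylsilyloxy)-2-[(2,4,6-trimethoxy-3-methylphenyl)methyl]phenol, via vinylketene 10 (not isolated), via vinylcyclobutenone 11 (not isolated), via dienylketene 12 (not isolated), via cyclohexadienone 13 (not isolated)
Conditions: PhMe, 80 → 110 °C, sealed tube, slight excess of 9
Reagents that add atoms: none
Why: Heating should open cyclobutenone 3 by 4π electrocyclic cleavage of its C1–C4 bond to vinylketene 10. Siloxyalkyne 9 then adds across the ketene C=C in a polar [2+2] cycloaddition to give vinylcyclobutenone 11, which forms C8–C8a and C6–C7. A second 4π opening gives dienylketene 12, and ring A is closed by a thermal disrotatory 6π electrocyclisation (C4a–C8a) to cyclohexadienone 13, which tautomerises to phenol 14. The closest known reaction type is the thermal benzannulation of cyclobutenones with alkoxy- and siloxyalkynes (Danheiser benzannulation), which gives highly substituted resorcinol derivatives. No stereocentre is formed in 14; the quaternary centre of 11 is racemic and is lost on ring opening. The selectivity needed is the [2+2] regiochemistry: the benzyl-bearing alkyne carbon must bond to the ketene carbonyl carbon. The oxygen-induced polarisation of the ynol ether, whose β-carbon is the nucleophile, secures this. The ketene oxygen therefore becomes the only free hydroxyl at C8a, next to the bridge carbon C8; C7 and C5 emerge as silyl and ethyl ethers, and C4a is the only ring A C–H.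

**Step 7**
Reactants: 14 5-ethoxy-4-methyl-3-(triisopropylsilyloxy)-2-[(2,4,6-trimethoxy-3-methylphenyl)methyl]phenol; 15 3-methylbut-2-enoyl chloride
Product: 16 5-ethoxy-4-methyl-3-(triisopropylsilyloxy)-2-[(2,4,6-trimethoxy-3-methylphenyl)methyl]phenyl 3-methylbut-2-enoate
Conditions: NaH, THF, 0 °C; then 15, 0 °C → rt
Reagents that add atoms: none
Why: O-acylation of the sodium phenoxide at the only free hydroxyl. Preforming the phenoxide avoids the amine-induced vinylketene pathway that would deconjugate the unsaturated acyl group.

**Step 8**
Reactants: 16 5-ethoxy-4-methyl-3-(triisopropylsilyloxy)-2-[(2,4,6-trimethoxy-3-methylphenyl)methyl]phenyl 3-methylbut-2-enoate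
Product: 18 5-ethoxy-2,2,6-trimethyl-7-(triisopropylsilyloxy)-8-[(2,4,6-trimethoxy-3-methylphenyl)methyl]chroman-4-one, via hydroxyaryl enone 17 (not isolated)
Conditions: hν (254 nm, quartz), degassed cyclohexane, rt; then DBU (cat.), CH2Cl2, rt
Reagents that add atoms: none
Why: Photo-Fries rearrangement. O–acyl homolysis gives a caged phenoxyl/acyl radical pair that can recombine productively only at C4a, because C8 and C6 are substituted. DBU should then promote the 6-endo-trig oxa-Michael addition of the C8a phenoxide to the β,β-dimethyl enone of 17; O5 is an ethyl ether and cannot compete.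

**Step 9**
Reactants: 18 5-ethoxy-2,2,6-trimethyl-7-(triisopropylsilyloxy)-8-[(2,4,6-trimethoxy-3-methylphenyl)methyl]chroman-4-one; 19 2-methylpropanoyl chloride
Product: 20 5-ethoxy-2,2,6-trimethyl-7-(triisopropylsilyloxy)-8-{[2,4,6-trimethoxy-3-methyl-5-(2-methylpropanoyl)phenyl]methyl}chroman-4-one
Conditions: TiCl4, CH2Cl2, −20 → 0 °C
Reagents that add atoms: none
Why: Friedel–Crafts acylation at C5', the only unsubstituted arene carbon of 18, activated by two ortho and one para methoxy groups. Ring A is fully substituted and deactivated by the C4 carbonyl. A mild Lewis acid at low temperature is chosen to spare the silyl ether and the bridge.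

**Step 10**
Reactants: 20 5-ethoxy-2,2,6-trimethyl-7-(triisopropylsilyloxy)-8-{[2,4,6-trimethoxy-3-methyl-5-(2-methylpropanoyl)phenyl]methyl}chroman-4-one
Product: 21 5-ethoxy-7-hydroxy-2,2,6-trimethyl-8-{[2,4,6-trimethoxy-3-methyl-5-(2-methylpropanoyl)phenyl]methyl}chroman-4-one
Conditions: Bu4NF, AcOH, THF, 0 °C
Reagents that add atoms: none
Why: Fluoride cleavage of the aryl silyl ether. The departing phenoxide is para to the C4 carbonyl, and the acetic acid buffer keeps the pyranone from opening by retro-oxa-Michael reaction.

**Step 11**
Reactants: 21 5-ethoxy-7-hydroxy-2,2,6-trimethyl-8-{[2,4,6-trimethoxy-3-methyl-5-(2-methylpropanoyl)phenyl]methyl}chroman-4-one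
Product: 22 5,7-dihydroxy-2,2,6-trimethyl-8-{[2,4,6-trihydroxy-3-methyl-5-(2-methylpropanoyl)phenyl]methyl}chroman-4-one
Conditions: BBr3 (excess), CH2Cl2, −78 → 0 °C; then H2O
Reagents that add atoms: none
Why: Lewis-acid dealkylation of the three methyl ethers and the ethyl ether by boron complexation and bromide attack at the alkyl carbon. The ethers flanking the two carbonyls should go first under chelation, and the aryl borates are deactivated towards ipso-protonation until aqueous work-up releases the phenols.

## Compound list

1 | 1-ethoxyprop-1-yne | CC#COCC | starting material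
2 | 4,4-dichloro-3-ethoxy-2-methylcyclobut-2-en-1-one | CCOC1=C(C)C(=O)C1(Cl)Cl | intermediate
3 | 3-ethoxy-2-methylcyclobut-2-en-1-one | CCOC1=C(C)C(=O)C1 | intermediate
4 | 1,3,5-trimethoxy-2-methylbenzene | COc1cc(OC)c(C)c(OC)c1 | starting material
5 | ethyl 2-oxo-2-(2,4,6-trimethoxy-3-methylphenyl)acetate | CCOC(=O)C(=O)c1c(OC)cc(OC)c(C)c1OC | intermediate
6 | ethyl 2-(2,4,6-trimethoxy-3-methylphenyl)acetate | CCOC(=O)Cc1c(OC)cc(OC)c(C)c1OC | intermediate
7 | lithium 1,1-dibromo-3-(2,4,6-trimethoxy-3-methylphenyl)prop-1-en-2-olate | [Li+].[O-]C(=C(Br)Br)Cc1c(OC)cc(OC)c(C)c1OC | intermediate (not isolated)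
8 | lithium 3-(2,4,6-trimethoxy-3-methylphenyl)prop-1-yn-1-olate | [Li+].[O-]C#CCc1c(OC)cc(OC)c(C)c1OC | intermediate (not isolated)
9 | triisopropyl{[3-(2,4,6-trimethoxy-3-methylphenyl)prop-1-yn-1-yl]oxy}silane | COc1cc(OC)c(C)c(OC)c1CC#CO[Si](C(C)C)(C(C)C)C(C)C | intermediate
10 | 3-ethoxy-2-methylbuta-1,3-dien-1-one | C=C(OCC)C(C)=C=O | intermediate (not isolated)
11 | racemic 4-(1-ethoxyethenyl)-4-methyl-3-(triisopropylsilyloxy)-2-[(2,4,6-trimethoxy-3-methylphenyl)methyl]cyclobut-2-en-1-one | CCOC(=C)C1(C)C(=O)C(Cc2c(OC)cc(OC)c(C)c2OC)=C1O[Si](C(C)C)(C(C)C)C(C)C | intermediate (not isolated)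
12 | (3E)-5-ethoxy-4-methyl-3-(triisopropylsilyloxy)-2-[(2,4,6-trimethoxy-3-methylphenyl)methyl]hexa-1,3,5-trien-1-one (ketene and ethoxyvinyl groups cis) | O=C=C(Cc1c(OC)cc(OC)c(C)c1OC)/C(O[Si](C(C)C)(C(C)C)C(C)C)=C(C)\C(=C)OCC | intermediate (not isolated)
13 | 5-ethoxy-4-methyl-3-(triisopropylsilyloxy)-2-[(2,4,6-trimethoxy-3-methylphenyl)methyl]cyclohexa-2,4-dien-1-one | CCOC1=C(C)C(O[Si](C(C)C)(C(C)C)C(C)C)=C(Cc2c(OC)cc(OC)c(C)c2OC)C(=O)C1 | intermediate (not isolated)
14 | 5-ethoxy-4-methyl-3-(triisopropylsilyloxy)-2-[(2,4,6-trimethoxy-3-methylphenyl)methyl]phenol | Oc1cc(OCC)c(C)c(O[Si](C(C)C)(C(C)C)C(C)C)c1Cc1c(OC)cc(OC)c(C)c1OC | intermediate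
15 | 3-methylbut-2-enoyl chloride | CC(C)=CC(Cl)=O | starting material
16 | 5-ethoxy-4-methyl-3-(triisopropylsilyloxy)-2-[(2,4,6-trimethoxy-3-methylphenyl)methyl]phenyl 3-methylbut-2-enoate | CC(C)=CC(=O)Oc1cc(OCC)c(C)c(O[Si](C(C)C)(C(C)C)C(C)C)c1Cc1c(OC)cc(OC)c(C)c1OC | intermediate
17 | 1-{6-ethoxy-2-hydroxy-5-methyl-4-(triisopropylsilyloxy)-3-[(2,4,6-trimethoxy-3-methylphenyl)methyl]phenyl}-3-methylbut-2-en-1-one | CC(C)=CC(=O)c1c(O)c(Cc2c(OC)cc(OC)c(C)c2OC)c(O[Si](C(C)C)(C(C)C)C(C)C)c(C)c1OCC | intermediate (not isolated)
18 | 5-ethoxy-2,2,6-trimethyl-7-(triisopropylsilyloxy)-8-[(2,4,6-trimethoxy-3-methylphenyl)methyl]chroman-4-one | CCOc1c(C)c(O[Si](C(C)C)(C(C)C)C(C)C)c(Cc2c(OC)cc(OC)c(C)c2OC)c2OC(C)(C)CC(=O)c12 | intermediate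
19 | 2-methylpropanoyl chloride (isobutyryl chloride) | CC(C)C(Cl)=O | starting material
20 | 5-ethoxy-2,2,6-trimethyl-7-(triisopropylsilyloxy)-8-{[2,4,6-trimethoxy-3-methyl-5-(2-methylpropanoyl)phenyl]methyl}chroman-4-one | CCOc1c(C)c(O[Si](C(C)C)(C(C)C)C(C)C)c(Cc2c(OC)c(C(=O)C(C)C)c(OC)c(C)c2OC)c2OC(C)(C)CC(=O)c12 | intermediate
21 | 5-ethoxy-7-hydroxy-2,2,6-trimethyl-8-{[2,4,6-trimethoxy-3-methyl-5-(2-methylpropanoyl)phenyl]methyl}chroman-4-one | CCOc1c(C)c(O)c(Cc2c(OC)c(C(=O)C(C)C)c(OC)c(C)c2OC)c2OC(C)(C)CC(=O)c12 | intermediate
22 | 5,7-dihydroxy-2,2,6-trimethyl-8-{[2,4,6-trihydroxy-3-methyl-5-(2-methylpropanoyl)phenyl]methyl}chroman-4-one | Cc1c(O)c(Cc2c(O)c(C)c(O)c3c2OC(C)(C)CC3=O)c(O)c(C(=O)C(C)C)c1O | target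

## Step count and risk

Total step count: 11. Longest linear sequence: 9 steps (4 to 22, steps 3–11). The cyclobutenone branch (steps 1 and 2) joins at step 6.

**Step 6 (key step).** The most likely failure is loss of the vinylketene or the alkyne along side paths. The donor-substituted cyclobutenone may open only at temperatures where the siloxyalkyne isomerises by 1,3-silyl shift from oxygen to carbon, and the new phenol can be acylated by unconsumed vinylketene. The fallback keeps alkyne 9 and generates the same vinylketene 10 at room temperature by a photochemical Wolff rearrangement. (1-Ethoxyvinyl)lithium is acylated with N-methoxy-N-methylpropanamide to give 2-ethoxypent-1-en-3-one F1. Its lithium enolate (LiN(SiMe3)2) is trifluoroacetylated with CF3CO2CH2CF3 to give 5-ethoxy-1,1,1-trifluoro-3-methylhex-5-ene-2,4-dione F2. Detrifluoroacetylative diazo transfer (MsN3, Et3N, wet MeCN) then gives 2-diazo-4-ethoxypent-4-en-3-one F3. Irradiation of F3 with 9 (300 nm, CH2Cl2, rt) should give 10 by migration of the ethoxyvinyl group, which is trapped as 11; brief warming to 80 °C completes the cascade. The fallback thus sets out from 9 and re-enters the route at 10 and hence at 14.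

**Step 5.** Proton transfer may win over carbonyl addition: the carbenoid can enolise the arylacetic ester, and excess alkyllithium can metalate C5' between two methoxy groups during the warm-up. The fallback sets out from 6. Reduction with i-Bu2AlH (−78 °C) gives 2-(2,4,6-trimethoxy-3-methylphenyl)acetaldehyde F4. Ohira–Bestmann homologation (dimethyl (1-diazo-2-oxopropyl)phosphonate, K2CO3, MeOH) gives 1,3,5-trimethoxy-2-methyl-4-(prop-2-yn-1-yl)benzene F5. Its lithium acetylide (n-BuLi) is oxidised with t-BuOOLi to ynolate 8, which is silylated as before, so the route is rejoined at 8 and 9.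

**Step 8.** The photo-Fries shift may be inefficient. The chelated hydroxy ketone product acts as an inner filter, the radical pair can escape the cage to return 14, and the electron-rich trimethoxyaryl ring may quench the excited ester by electron transfer. The fallback sets out from 14. Magnesium-mediated ortho-formylation (MgCl2, Et3N, paraformaldehyde) at the only free ortho position gives 6-ethoxy-2-hydroxy-5-methyl-4-(triisopropylsilyloxy)-3-[(2,4,6-trimethoxy-3-methylphenyl)methyl]benzaldehyde F6. Addition of (2-methylprop-1-en-1-yl)magnesium bromide gives racemic 3-ethoxy-2-(1-hydroxy-3-methylbut-2-en-1-yl)-4-methyl-5-(triisopropylsilyloxy)-6-[(2,4,6-trimethoxy-3-methylphenyl)methyl]phenol F7, which is handled without acid and oxidised with MnO2 to enone 17. The route is rejoined at 17, which DBU closes to 18.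

**Step 9.** The Lewis acid may induce ipso attack at C1' with loss of the benzylic bridge (retro-Friedel–Crafts), or strip the silyl ether so that O7 is acylated; the acylium ion may also react slowly at the hindered C5'. The fallback sets out from 18 and uses a small electrophile without a metal Lewis acid. Vilsmeier–Haack formylation (POCl3, DMF) gives 3-{[5-ethoxy-2,2,6-trimethyl-4-oxo-7-(triisopropylsilyloxy)chroman-8-yl]methyl}-2,4,6-trimethoxy-5-methylbenzaldehyde F8. Aldehyde-selective addition of i-PrMgCl with LaCl3·2LiCl (−78 °C) gives racemic 5-ethoxy-8-{[3-(1-hydroxy-2-methylpropyl)-2,4,6-trimethoxy-5-methylphenyl]methyl}-2,2,6-trimethyl-7-(triisopropylsilyloxy)chroman-4-one F9. Oxidation with Dess–Martin periodinane returns to the route at 20.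

**Step 11.** The free O7–H of 21 liberates HBr with BBr3. In the presence of excess Lewis acid this can promote scission of the bridge, or opening of the pyranone and re-closure on O5. Cleavage of the unchelated C2' methyl ether may also be incomplete. The fallback changes the order of unmasking and sets out from 20. BBr3 acts on the fully capped substrate, where no O–H and hence no HBr is present before the quench, to give 5-hydroxy-2,2,6-trimethyl-7-(triisopropylsilyloxy)-8-{[2,4,6-trihydroxy-3-methyl-5-(2-methylpropanoyl)phenyl]methyl}chroman-4-one F10. Non-basic desilylation with Et3N·3HF in THF then gives 22 directly; any material already desilylated by BBr3 is 22 itself.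

## Further compounds

F1 | step 6 | 2-ethoxypent-1-en-3-one | CCC(=O)C(=C)OCC
F2 | step 6 | racemic 5-ethoxy-1,1,1-trifluoro-3-methylhex-5-ene-2,4-dione | CC(C(=O)C(F)(F)F)C(=O)C(=C)OCC
F3 | step 6 | 2-diazo-4-ethoxypent-4-en-3-one | CC(=[N+]=[N-])C(=O)C(=C)OCC
F4 | step 5 | 2-(2,4,6-trimethoxy-3-methylphenyl)acetaldehyde | O=CCc1c(OC)cc(OC)c(C)c1OC
F5 | step 5 | 1,3,5-trimethoxy-2-methyl-4-(prop-2-yn-1-yl)benzene | C#CCc1c(OC)cc(OC)c(C)c1OC
F6 | step 8 | 6-ethoxy-2-hydroxy-5-methyl-4-(triisopropylsilyloxy)-3-[(2,4,6-trimethoxy-3-methylphenyl)methyl]benzaldehyde | CCOc1c(C)c(O[Si](C(C)C)(C(C)C)C(C)C)c(Cc2c(OC)cc(OC)c(C)c2OC)c(O)c1C=O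
F7 | step 8 | racemic 3-ethoxy-2-(1-hydroxy-3-methylbut-2-en-1-yl)-4-methyl-5-(triisopropylsilyloxy)-6-[(2,4,6-trimethoxy-3-methylphenyl)methyl]phenol | CCOc1c(C)c(O[Si](C(C)C)(C(C)C)C(C)C)c(Cc2c(OC)cc(OC)c(C)c2OC)c(O)c1C(O)C=C(C)C
F8 | step 9 | 3-{[5-ethoxy-2,2,6-trimethyl-4-oxo-7-(triisopropylsilyloxy)chroman-8-yl]methyl}-2,4,6-trimethoxy-5-methylbenzaldehyde | CCOc1c(C)c(O[Si](C(C)C)(C(C)C)C(C)C)c(Cc2c(OC)c(C=O)c(OC)c(C)c2OC)c2OC(C)(C)CC(=O)c12
F9 | step 9 | racemic 5-ethoxy-8-{[3-(1-hydroxy-2-methylpropyl)-2,4,6-trimethoxy-5-methylphenyl]methyl}-2,2,6-trimethyl-7-(triisopropylsilyloxy)chroman-4-one | CCOc1c(C)c(O[Si](C(C)C)(C(C)C)C(C)C)c(Cc2c(OC)c(C(O)C(C)C)c(OC)c(C)c2OC)c2OC(C)(C)CC(=O)c12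
F10 | step 11 | 5-hydroxy-2,2,6-trimethyl-7-(triisopropylsilyloxy)-8-{[2,4,6-trihydroxy-3-methyl-5-(2-methylpropanoyl)phenyl]methyl}chroman-4-one | Cc1c(O)c(Cc2c(O[Si](C(C)C)(C(C)C)C(C)C)c(C)c(O)c3c2OC(C)(C)CC3=O)c(O)c(C(=O)C(C)C)c1O
A1 | alternative 1 | 1-[2-hydroxy-3-[[2-hydroxy-4,6-dimethoxy-5-methyl-3-(2-methylpropanoyl)phenyl]methyl]-4,6-dimethoxy-5-methylphenyl]-3-methylbut-2-en-1-one | CC(C)C(=O)c1c(O)c(Cc2c(O)c(C(=O)C=C(C)C)c(OC)c(C)c2OC)c(OC)c(C)c1OC
A2 | alternative 1 | 2-{[2,4-dimethoxy-3-methyl-6-(2-methylpropanoyloxy)phenyl]methyl}-3,5-dimethoxy-4-methylphenyl 3-methylbut-2-enoate | CC(C)C(=O)Oc1cc(OC)c(C)c(OC)c1Cc1c(OC(=O)C=C(C)C)cc(OC)c(C)c1OC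
A3 | alternative 1 | 2,2'-methylenebis(3,5-dimethoxy-4-methylphenol) | COc1cc(O)c(Cc2c(O)cc(OC)c(C)c2OC)c(OC)c1C
A4 | alternative 2 | 5-hydroxy-2,2,6-trimethyl-7-(triisopropylsilyloxy)chroman-4-one | CC1(C)CC(=O)c2c(O)c(C)c(O[Si](C(C)C)(C(C)C)C(C)C)cc2O1
A5 | alternative 2 | 6-(2-diazoacetyl)-2,2-dimethyl-2,3-dihydro-4H-pyran-4-one | CC1(C)CC(=O)C=C(O1)C(=O)C=[N+]=[N-]
A6 | alternative 2 | triisopropyl(prop-1-yn-1-yloxy)silane | CC#CO[Si](C(C)C)(C(C)C)C(C)C
A7 | alternative 3 | racemic 5,7-dimethoxy-2,2,6-trimethylchroman-4-ol | CC1(C)CC(O)c2c(OC)c(C)c(OC)cc2O1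
A8 | alternative 3 | 6-hydroxy-2,4-dimethoxy-3-methylbenzaldehyde | O=Cc1c(O)cc(OC)c(C)c1OC
A9 | alternative 3 | 2-methylprop-1-ene (isobutene) | CC(C)=C
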